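The locants are C1 (quaternary methyl-bearing fusion carbon), C4 (isopropyl carbinol), C5 (fusion CH), C6 (anisoyloxy carbon), C7 (CH2), C8=C9 (alkene) and C10 (acetoxy carbon). The seven-membered ring is a masked cyclohepta-1,4-diene: the C8=C9 alkene and an enolised C6 oxygen (C5=C6) flank C7H2 beside quaternary C1. It is disconnected at C7–C8 and C10–C1 by a rhodium vinylcarbenoid formal (4+3) cycloaddition. Cyclopropanation of a 2-silyloxydiene and Cope rearrangement of the divinylcyclopropane close the seven-membered ring onto the cyclopentene and create C1 in one operation. The precursor, a 1-(1-silyloxyvinyl)cyclopentene carrying C4 intact, comes from (S)-terpinen-4-ol by ozonolysis and aldol ring contraction.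

Key step: step 8

Remark: commercial (S)-terpinen-4-ol is assumed to be of high enantiomeric purity (it is enriched beforehand if it is not).

Naming convention: "daucane" means bicyclo[5.3.0]decane with CH3 on C1 and C8 (the C8 carbon substituent is C14) and isopropyl on C4. C2 and C3 are the cyclopentane CH2 groups. β is the face of the C1 methyl group and α the face of H-5. The target is therefore the trans-fused 1β-CH3, 5α-H, 4β-OH, 4α-isopropyl, 6α-anisoyloxy, 10β-acetoxy compound.

Step 1
Reactants: 1 (S)-terpinen-4-ol
Product: 2 (S)-terpinen-4-ol triethylsilyl ether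
Conditions: TESOTf, 2,6-lutidine, CH2Cl2, −78 → 0 °C
Reagents that add atoms: triethylsilyl trifluoromethanesulfonate CC[Si](CC)(CC)OS(=O)(=O)C(F)(F)F
Why: A silyl triflate with a hindered pyridine base silylates even a tertiary alcohol (silyl ether formation), and masking the C4 hydroxyl prevents retro-aldol cleavage and dehydration of the β-oxygenated carbonyl compounds that follow, the stereocentre being untouched.

Step 2
Reactants: 2 (S)-terpinen-4-ol triethylsilyl ether
Product: 4 (S)-3-isopropyl-6-oxo-3-(triethylsilyloxy)heptanal, via ozonide 3 (not isolated)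
Conditions: O3, CH2Cl2, −78 °C; then Me2S, −78 °C → rt
Reagents that add atoms: ozone [O-][O+]=O
Why: Ozonolysis (cycloaddition to the only C=C, rearrangement to the ozonide and reductive cleavage by the sulfide) opens the cyclohexene to the keto aldehyde, and the silyl ether is inert to ozone.

Step 3
Reactants: 4 (S)-3-isopropyl-6-oxo-3-(triethylsilyloxy)heptanal
Product: 5 (R)-5-isopropyl-2-methyl-5-(triethylsilyloxy)cyclopent-1-ene-1-carbaldehyde
Conditions: piperidine (cat.), AcOH (cat.), toluene, rt → 60 °C
Reagents that add atoms: none
Why: Intramolecular aldol condensation under amine/acid catalysis, in which the aldehyde forms its enamine far faster than the ketone, so that the aldehyde α-carbon attacks the methyl ketone in a five-membered closure and dehydration gives the tetrasubstituted enal and not the isomeric acetylcyclopentene, while the mild buffer keeps β-elimination of the silyloxy group in check.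

Step 4
Reactants: 5 (R)-5-isopropyl-2-methyl-5-(triethylsilyloxy)cyclopent-1-ene-1-carbaldehyde
Product: 6 1-[(R)-5-isopropyl-2-methyl-5-(triethylsilyloxy)cyclopent-1-en-1-yl]ethanol (carbinol epimers)
Conditions: MeMgBr, THF, −78 → 0 °C; aqueous work-up
Reagents that add atoms: methylmagnesium bromide C[Mg]Br
Why: Grignard 1,2-addition to the aldehyde is favoured over conjugate addition at the fully substituted β-carbon, and the new carbinol centre, formed as a mixture, is removed again by the oxidation in step 5.

Step 5
Reactants: 6 1-[(R)-5-isopropyl-2-methyl-5-(triethylsilyloxy)cyclopent-1-en-1-yl]ethanol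
Product: 7 1-[(R)-5-isopropyl-2-methyl-5-(triethylsilyloxy)cyclopent-1-en-1-yl]ethanone
Conditions: Dess–Martin periodinane, CH2Cl2, 0 °C → rt
Reagents that add atoms: none
Why: Dess–Martin oxidation converts the secondary allylic alcohol into the methyl ketone under near-neutral conditions that the silyl ether and the alkene tolerate.

Step 6
Reactants: 7 1-[(R)-5-isopropyl-2-methyl-5-(triethylsilyloxy)cyclopent-1-en-1-yl]ethanone
Product: 8 2-silyloxydiene tert-butyl({1-[(R)-5-isopropyl-2-methyl-5-(triethylsilyloxy)cyclopent-1-en-1-yl]ethenyl}oxy)dimethylsilane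
Conditions: LiN(iPr)2 (LDA), THF, −78 °C; then TBSCl, DMPU, −78 → 0 °C; used without delay
Reagents that add atoms: tert-butyldimethylsilyl chloride CC(C)(C)[Si](C)(C)Cl
Why: Kinetic deprotonation of an enone by a hindered lithium amide takes place at the α′-methyl group (cross-conjugated enolate), and O-silylation traps it as the 2-silyloxy-1,3-diene (silyl enol ether formation) without creating a stereocentre or touching C4.

Step 7
Reactants: 9 methyl but-3-enoate
Product: 10 methyl 2-diazobut-3-enoate
Conditions: 4-acetamidobenzenesulfonyl azide (p-ABSA), DBU, MeCN, 0 °C; kept cold and used the same day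
Reagents that add atoms: 4-acetamidobenzenesulfonyl azide CC(=O)Nc1ccc(cc1)S(=O)(=O)N=[N+]=[N-]
Why: Regitz diazo transfer, in which DBU forms the dienolate of the β,γ-unsaturated ester and its α-carbon attacks the sulfonyl azide, gives the vinyldiazoacetate, which must be used fresh because it electrocyclises to a pyrazole on standing.

Step 8
Reactants: 8 2-silyloxydiene; 10 methyl 2-diazobut-3-enoate
Product: 12 methyl 6-(tert-butyldimethylsilyloxy)-4β-(triethylsilyloxy)dauca-5,8-dien-14-oate, via cis-divinylcyclopropane 11 (not isolated)
Conditions: Rh2(S-DOSP)4 (dirhodium tetrakis[N-(4-dodecylbenzenesulfonyl)-(S)-prolinate], 2 mol%), degassed hexanes, −40 °C, slow addition of 10 (2 equiv); then rt → 60 °C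
Reagents that add atoms: none
Why: Rh2(S-DOSP)4 converts 10 into a donor/acceptor vinylcarbenoid whose carbenoid carbon C8 adds across the terminal silyl enol ether C6=C7 of 8 to give cis-divinylcyclopropane 11, and a [3,3]-sigmatropic shift through a boat transition state then breaks C6–C8 and forms C10–C1, so that C7–C8 and C10–C1 are the net new bonds. The closest known reaction type is the dirhodium-carboxylate-catalysed tandem cyclopropanation/Cope rearrangement of vinyldiazoacetates with 1,3-dienes (formal (4+3) cycloaddition), which is documented for 2-silyloxydienes and for diene termini that become quaternary. The three-membered ring closes by concerted (2+1) carbene transfer and is consumed again, while the seven-membered ring closes by the sigmatropic C10–C1 bond formation, a strain-releasing ring expansion helped by the silyloxy donor and ester acceptor on the bond that breaks. The one lasting new stereocentre, C1, is fixed by the absolute configuration of the cyclopropane (C6 and C8), which the chiral catalyst imposes and the boat geometry relays stereospecifically; the S-configured catalyst is selected from the usual model in which the alkene substituent ends cis to the carbenoid vinyl group, so that C10 bonds to the α face of the cyclopentene, and this assignment is to be confirmed on the first run. The step needs site selectivity for C6=C7 over the tetrasubstituted ring alkene (secured by its electron richness and accessibility), carbenoid-carbon over vinylogous reactivity (secured by the hydrocarbon solvent and the electron-rich prolinate catalyst) and a cis relationship of the two alkenyl groups (the normal outcome for these carbenoids). Gentle heating is planned because the C1 methyl group points into the boat and slows the rearrangement, but the temperature is kept as low as possible so that ionisation of the push–pull cyclopropane does not erode the stereochemical relay.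

Step 9
Reactants: 12 methyl 6-(tert-butyldimethylsilyloxy)-4β-(triethylsilyloxy)dauca-5,8-dien-14-oate
Product: 13 6-(tert-butyldimethylsilyloxy)-4β-(triethylsilyloxy)dauca-5,8-dien-14-ol
Conditions: iBu2AlH (DIBAL-H, 2.5 equiv), CH2Cl2, −78 °C; aq. KNaC4H4O6 (potassium sodium tartrate) work-up
Reagents that add atoms: none
Why: DIBAL-H reduces the conjugated ester by two hydride additions (1,2-reduction) to the primary allylic alcohol at −78 °C, while the silyl enol ether that masks the C6 carbonyl and the tertiary silyl ether are inert to the aluminium hydride.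

Step 10
Reactants: 13 6-(tert-butyldimethylsilyloxy)-4β-(triethylsilyloxy)dauca-5,8-dien-14-ol
Product: 15 6-(tert-butyldimethylsilyloxy)-4β-(triethylsilyloxy)dauca-5,8-diene, via allylic mesylate 14 (not isolated)
Conditions: MsCl, Et3N, THF, −40 °C; then LiEt3BH, −78 → 0 °C
Reagents that add atoms: none
Why: Sulfonylation of the primary allylic alcohol and direct SN2 displacement of the mesylate by the strongly nucleophilic hydride LiEt3BH (deoxygenation through sulfonate reduction) turn CH2OH into the C8 methyl group without moving the C8=C9 alkene, and both silyl groups are stable to base and hydride.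

Step 11
Reactants: 15 6-(tert-butyldimethylsilyloxy)-4β-(triethylsilyloxy)dauca-5,8-diene
Product: 16 4β-hydroxy-5α-dauc-8-en-6-one (trans-fused)
Conditions: HF·pyridine, excess pyridine, THF, 0 °C → rt
Reagents that add atoms: none
Why: In this buffered fluoride desilylation the silyl enol ether is cleaved first with protonation of C5 on the α face, away from the 1β-methyl group and the still silylated 4β-oxygen, which sets the trans ring fusion by substrate control; the tertiary triethylsilyl ether then falls more slowly in a medium mild enough to leave the β,γ-unsaturated β-hydroxy ketone unconjugated and undehydrated.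

Step 12
Reactants: 16 4β-hydroxy-5α-dauc-8-en-6-one
Product: 17 5α-dauc-8-ene-4β,6α-diol
Conditions: Me4NBH(OAc)3, MeCN/AcOH, −30 °C
Reagents that add atoms: none
Why: In this Saksena–Evans hydroxyl-directed reduction the 4β-hydroxyl exchanges onto boron and delivers hydride intramolecularly to the β face of the C6 carbonyl through a six-membered transition state, which sets the 6α (1,3-anti) alcohol against the shielding of that face by the C1 methyl group, and the weakly acidic medium avoids retro-aldol cleavage and alkene migration.

Step 13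
Reactants: 17 5α-dauc-8-ene-4β,6α-diol; 18 4-methoxybenzoyl chloride
Product: 19 6α-(4-methoxybenzoyloxy)-5α-dauc-8-en-4β-ol
Conditions: Et3N, DMAP (cat.), CH2Cl2, 0 °C → rt
Reagents that add atoms: none
Why: DMAP-catalysed acylation (esterification) takes place only at the secondary C6 alcohol, because the tertiary C4 alcohol flanked by the isopropyl group is too hindered to react under these conditions.

Step 14
Reactants: 19 6α-(4-methoxybenzoyloxy)-5α-dauc-8-en-4β-ol
Product: 20 4β-hydroxy-6α-(4-methoxybenzoyloxy)-5α-dauc-8-en-10-one
Conditions: CrO3, 3,5-dimethylpyrazole, CH2Cl2, −20 °C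
Reagents that add atoms: chromium trioxide O=[Cr](=O)=O
Why: Allylic C–H oxidation by the CrO3–3,5-dimethylpyrazole complex attacks the allylic methylene on the less substituted alkene carbon (C10, the pattern known from the oxidation of 5-ene steroids to 7-ketones), whereas C7 is deactivated by the neighbouring acyloxy group and the vinylic methyl is a poorer hydrogen donor, and the tertiary alcohol and the ester survive.

Step 15
Reactants: 20 4β-hydroxy-6α-(4-methoxybenzoyloxy)-5α-dauc-8-en-10-one
Product: 21 6α-(4-methoxybenzoyloxy)-5α-dauc-8-ene-4β,10β-diol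
Conditions: NaBH4, CeCl3·7H2O, MeOH, −78 → −40 °C
Reagents that add atoms: none
Why: In the Luche reduction the cerium-activated enone carbonyl is attacked 1,2 by borohydride from the α face, opposite the methyl group on the adjacent quaternary C1, which sets the 10β alcohol, and the ester is not touched at low temperature.

Step 16
Reactants: 21 6α-(4-methoxybenzoyloxy)-5α-dauc-8-ene-4β,10β-diol
Product: 22 10β-acetoxy-6α-(4-methoxybenzoyloxy)-5α-dauc-8-en-4β-ol (target CNP0256979.3)
Conditions: Ac2O, pyridine, DMAP (cat.), CH2Cl2, 0 °C → rt
Reagents that add atoms: acetic anhydride CC(=O)OC(C)=O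
Why: DMAP-catalysed acetylation (esterification) of the secondary allylic alcohol is selective over the hindered tertiary C4 alcohol and delivers the target without a final deprotection.

Compound list
1 | (S)-terpinen-4-ol, (S)-4-methyl-1-(propan-2-yl)cyclohex-3-en-1-ol | CC1=CC[C@](O)(C(C)C)CC1 | starting material
2 | (S)-terpinen-4-ol triethylsilyl ether | CC1=CC[C@](O[Si](CC)(CC)CC)(C(C)C)CC1 | intermediate
3 | ozonide of 2 (1,2,4-trioxolane across the former C=C, both ozonide diastereomers, not isolated) | CC12CC[C@@](O[Si](CC)(CC)CC)(C(C)C)CC(OO1)O2 | intermediate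
4 | (S)-3-isopropyl-6-oxo-3-(triethylsilyloxy)heptanal | CC(=O)CC[C@@](O[Si](CC)(CC)CC)(C(C)C)CC=O | intermediate
5 | (R)-5-isopropyl-2-methyl-5-(triethylsilyloxy)cyclopent-1-ene-1-carbaldehyde | CC1=C(C=O)[C@](O[Si](CC)(CC)CC)(C(C)C)CC1 | intermediate
6 | 1-[(R)-5-isopropyl-2-methyl-5-(triethylsilyloxy)cyclopent-1-en-1-yl]ethanol (carbinol epimers) | CC1=C(C(C)O)[C@](O[Si](CC)(CC)CC)(C(C)C)CC1 | intermediate
7 | 1-[(R)-5-isopropyl-2-methyl-5-(triethylsilyloxy)cyclopent-1-en-1-yl]ethanone | CC1=C(C(C)=O)[C@](O[Si](CC)(CC)CC)(C(C)C)CC1 | intermediate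
8 | tert-butyl({1-[(R)-5-isopropyl-2-methyl-5-(triethylsilyloxy)cyclopent-1-en-1-yl]ethenyl}oxy)dimethylsilane (2-silyloxydiene) | CC1=C(C(=C)O[Si](C)(C)C(C)(C)C)[C@](O[Si](CC)(CC)CC)(C(C)C)CC1 | intermediate
9 | methyl but-3-enoate | C=CCC(=O)OC | starting material
10 | methyl 2-diazobut-3-enoate | COC(=O)C(=[N+]=[N-])C=C | intermediate
11 | methyl 2-(tert-butyldimethylsilyloxy)-2-[(R)-5-isopropyl-2-methyl-5-(triethylsilyloxy)cyclopent-1-en-1-yl]-1-vinylcyclopropane-1-carboxylate, vinyl and cyclopentenyl cis (not isolated) | C=C[C@@]1(C(=O)OC)C[C@@]1(O[Si](C)(C)C(C)(C)C)C2=C(C)CC[C@@]2(O[Si](CC)(CC)CC)C(C)C | intermediate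
12 | methyl 6-(tert-butyldimethylsilyloxy)-4β-(triethylsilyloxy)dauca-5,8-dien-14-oate (C5=C6 silyl enol ether, C8=C9 with CO2Me on C8, 1β-CH3, 4α-isopropyl) | COC(=O)C1=CC[C@@]2(C)CC[C@@](O[Si](CC)(CC)CC)(C(C)C)C2=C(O[Si](C)(C)C(C)(C)C)C1 | intermediate
13 | 6-(tert-butyldimethylsilyloxy)-4β-(triethylsilyloxy)dauca-5,8-dien-14-ol | OCC1=CC[C@@]2(C)CC[C@@](O[Si](CC)(CC)CC)(C(C)C)C2=C(O[Si](C)(C)C(C)(C)C)C1 | intermediate
14 | 14-mesylate of 13 (not isolated) | CS(=O)(=O)OCC1=CC[C@@]2(C)CC[C@@](O[Si](CC)(CC)CC)(C(C)C)C2=C(O[Si](C)(C)C(C)(C)C)C1 | intermediate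
15 | 6-(tert-butyldimethylsilyloxy)-4β-(triethylsilyloxy)dauca-5,8-diene | CC1=CC[C@@]2(C)CC[C@@](O[Si](CC)(CC)CC)(C(C)C)C2=C(O[Si](C)(C)C(C)(C)C)C1 | intermediate
16 | 4β-hydroxy-5α-dauc-8-en-6-one (trans-fused) | O=C1CC(C)=CC[C@@]2(C)CC[C@@](O)(C(C)C)[C@H]12 | intermediate
17 | 5α-dauc-8-ene-4β,6α-diol | O[C@H]1CC(C)=CC[C@@]2(C)CC[C@@](O)(C(C)C)[C@H]12 | intermediate
18 | 4-methoxybenzoyl chloride | COc1ccc(C(Cl)=O)cc1 | starting material
19 | 6α-(4-methoxybenzoyloxy)-5α-dauc-8-en-4β-ol | COc1ccc(C(=O)O[C@H]2CC(C)=CC[C@@]3(C)CC[C@@](O)(C(C)C)[C@H]23)cc1 | intermediate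
20 | 4β-hydroxy-6α-(4-methoxybenzoyloxy)-5α-dauc-8-en-10-one | COc1ccc(C(=O)O[C@H]2CC(C)=CC(=O)[C@@]3(C)CC[C@@](O)(C(C)C)[C@H]23)cc1 | intermediate
21 | 6α-(4-methoxybenzoyloxy)-5α-dauc-8-ene-4β,10β-diol | COc1ccc(C(=O)O[C@H]2CC(C)=C[C@H](O)[C@@]3(C)CC[C@@](O)(C(C)C)[C@H]23)cc1 | intermediate
22 | 10β-acetoxy-6α-(4-methoxybenzoyloxy)-5α-dauc-8-en-4β-ol (CNP0256979.3) | COc1ccc(C(=O)O[C@H]2CC(C)=C[C@H](OC(C)=O)[C@@]3(C)CC[C@@](O)(C(C)C)[C@H]23)cc1 | target

Total step count: 16 steps. Longest linear sequence: 15 steps (steps 1–6 and 8–16, from 1 to 22); step 7 is the one-step side branch.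

Steps most likely to fail

Step 8. The cyclopropanation may take the unwanted facial sense or place the two alkenyl groups trans. The Cope step may stall because the C1 methyl group points into the boat. Ionisation of the donor/acceptor cyclopropane may erode the stereochemical relay, and the diene may attack the vinylogous carbenoid terminus. The fallback builds the same bicycle without a carbenoid and sets out from enal 5.
- CH2=CHCH2MgBr adds to the aldehyde to give allyl carbinol F1.
- Anionic oxy-Cope rearrangement (KH, 18-crown-6, THF, quenched cold) transfers the allyl group to C1 and creates the quaternary centre, giving aldehyde F2 after protonation. Its C5 centre can be equilibrated with DBU because no alkene can migrate at this stage. C1 rests on substrate control only, so its epimers are separated here.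
- CH2=C(CH3)CH2MgCl gives dienol F3.
- Ring-closing metathesis with the second-generation Grubbs catalyst RuCl2(=CHPh)(H2IMes)(PCy3) forms C8=C9 and the seven-membered ring in cycloheptenol F4 (C6 epimers).
- HF·pyridine removes the silyl ether. The 6α-alcohol so obtained is diol 17, where the fallback rejoins the route. The 6β-epimer F5 is oxidised at its secondary alcohol with Dess–Martin periodinane to hydroxy ketone 16 and fed into step 12.

Step 11. Protonation of the enol ether on the β face would give the cis-fused ketone. The prolonged fluoride treatment needed for the tertiary silyl ether could also let the C8=C9 alkene drift into conjugation or trigger loss of the C4 oxygen. The fallback separates the two events and changes how C5 receives its proton. Diene 15 is treated with Bu4NF buffered with AcOH in THF at −78 °C, so that the free enolate is generated by fluoride and protonated kinetically by the external acid while the C4 silyl ether still shields the β face. The triethylsilyl-protected ketone F6 is isolated. A short, separate exposure of F6 to HF·pyridine/pyridine at 0 °C then gives hydroxy ketone 16, where the route is rejoined.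

Step 14. Oxidation could occur at C7 or at the vinylic methyl group instead of C10, stall at the neopentylic methylene, or go too far. The fallback places the oxygen by an epoxide-based 1,3-transposition and sets out from anisate 19.
- mCPBA gives epoxide F7.
- PhSeNa (from PhSeSePh and NaBH4 in EtOH) opens it at the less substituted C9 to give hydroxy selenide F8.
- H2O2 oxidises this to selenoxide F9, which undergoes syn-elimination towards C10, the only neighbouring carbon that bears hydrogen, to give tertiary allylic alcohol F10 (C8–OH, C9=C10).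
- Pyridinium chlorochromate (C5H5NH)[CrO3Cl] then effects the oxidative 1,3-transposition (Babler–Dauben oxidation) to enone 20, where the route is rejoined.

Further compounds
F1 | step 8 | 1-[(R)-5-isopropyl-2-methyl-5-(triethylsilyloxy)cyclopent-1-en-1-yl]but-3-en-1-ol (carbinol epimers) | CC1=C(C(O)CC=C)[C@](O[Si](CC)(CC)CC)(C(C)C)CC1
F2 | step 8 | 2-allyl-5-isopropyl-2-methyl-5-(triethylsilyloxy)cyclopentane-1-carbaldehyde (CHO cis to the C1 methyl and to the silyloxy group, trans to allyl) | O=C[C@@H]1[C@@](C)(CC=C)CC[C@@]1(O[Si](CC)(CC)CC)C(C)C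
F3 | step 8 | 1-[2-allyl-5-isopropyl-2-methyl-5-(triethylsilyloxy)cyclopentyl]-3-methylbut-3-en-1-ol (carbinol epimers) | C=C(C)CC(O)[C@@H]1[C@@](C)(CC=C)CC[C@@]1(O[Si](CC)(CC)CC)C(C)C
F4 | step 8 | 4β-(triethylsilyloxy)-5α-dauc-8-en-6-ol (C6 epimers) | OC1CC(C)=CC[C@@]2(C)CC[C@@](O[Si](CC)(CC)CC)(C(C)C)[C@H]12
F5 | step 8 | 5α-dauc-8-ene-4β,6β-diol (C6 epimer of 17) | O[C@@H]1CC(C)=CC[C@@]2(C)CC[C@@](O)(C(C)C)[C@H]12
F6 | step 11 | 4β-(triethylsilyloxy)-5α-dauc-8-en-6-one | O=C1CC(C)=CC[C@@]2(C)CC[C@@](O[Si](CC)(CC)CC)(C(C)C)[C@H]12
F7 | step 14 | 8,9-epoxide of 19 (either epoxide face) | COc1ccc(C(=O)O[C@H]2CC4(C)OC4C[C@@]3(C)CC[C@@](O)(C(C)C)[C@H]23)cc1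
F8 | step 14 | 9-phenylselanyl-4β,8-diol 6α-anisate (from trans opening of F7) | COc1ccc(C(=O)O[C@H]2CC(C)(O)C([Se]c4ccccc4)C[C@@]3(C)CC[C@@](O)(C(C)C)[C@H]23)cc1
F9 | step 14 | selenoxide of F8 | COc1ccc(C(=O)O[C@H]2CC(C)(O)C([Se](=O)c4ccccc4)C[C@@]3(C)CC[C@@](O)(C(C)C)[C@H]23)cc1
F10 | step 14 | 6α-(4-methoxybenzoyloxy)-5α-dauc-9-ene-4β,8-diol (tertiary allylic alcohol) | COc1ccc(C(=O)O[C@H]2CC(C)(O)C=C[C@@]3(C)CC[C@@](O)(C(C)C)[C@H]23)cc1
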